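We have to choose a temperature schedule for this flask, and the choice rests on how heat moves target and side product against each other.

    substrate + free catalyst → free catalyst + open intermediate (k1 = 290 /M/s, Ea1 = 38.0 kJ/mol)
    second catalyst + open intermediate ⇌ catalyst intermediate (K2 = 21000 /M, k2 = 45000 /M/s, Ea2 = 15.0 kJ/mol, ΔH2 = −4.00 kJ/mol)
    reagent + catalyst intermediate ⇌ second catalyst + target (K3 = 0.0094, k3 = 140 /M/s, Ea3 = 40.0 kJ/mol, ΔH3 = −19.0 kJ/mol)
    substrate + open intermediate → side product (k4 = 1.3 /M/s, Ea4 = 56.0 kJ/mol)
    2 substrate → self-condensation product (k5 = 4.6 /M/s, Ea5 = 68.0 kJ/mol)
    (constants at 70 °C)

| flask | substrate | reagent | free catalyst | second catalyst | temperature | time | remark |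
|---|---|---|---|---|---|---|---|
| noon | 2.0 mM | 1.90 mM | 50 µM | 1.1 µM | 100 °C | 1.0 min |  |
| midnight | 2.0 mM | 1.90 mM | 50 µM | 1.1 µM | 70 °C | 1.0 min |  |
| dawn | 2.0 mM | 1.90 mM | 50 µM | 1.1 µM |  | 1.0 min | at 70 °C until 12 s, from then on at 100 °C |
| winter | 2.0 mM | 1.90 mM | 50 µM | 1.1 µM | 85 °C | 1.0 min |  |

- a species is counted by the substrate in it: one side product or self-condensation product counts as two
- where a step has two of a species, its rate is k times that concentration squared, and two are used at each turn
- the list of constants is for 70 °C, to be carried to other temperatures by the activation energies and enthalpies

- which flask leads in share of target in all that became target or side product ("all alike" within 1.5 percentage points) (noon / midnight / dawn / winter / all alike)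
- share of target in all that became target or side product, noon
- share of target in all that became target or side product, midnight
- share of target in all that became target or side product, dawn
- share of target in all that became target or side product, winter

Counted by the substrate in them, target weighs one and side product two. We reckon by freezing what hardly moves.

1. Temperature. Each k is multiplied by the exp of Ea/R times the reciprocal reference temperature minus the reciprocal flask temperature.

2. Free catalyst returns at each turn, so its c stays at the charge. Substrate therefore enters open intermediate at a·c(substrate), where a = k(open)·c(free catalyst) is a pseudo-first-order constant, and k(open) belongs to the first step. At noon a is 0.0423 /s. Self-condensation starts faster, at B = 0.125 /s, where B is reckoned on the charge and the real pull of this step falls in proportion to c(substrate).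

3. Integrating this pair of losses, and leaving out the substrate that side product draws, gives the amount entered: n = (a·c(substrate charged)/B)·ln(1 + (B/a)(1 − exp(−a·t))). Noon gets 0.889 mM. Midnight, with a = 0.0145 /s and B = 0.0184 /s, gets 0.871 mM.

4. We take c(open intermediate) as n, which overstates it by what has already gone on to target and side product, so side product forms at k(side)·c(substrate)·n while n grows at a·c(substrate). Dividing one by the other removes both time and substrate, so counted side product equals g times n squared, with g = k(side)/a, the side-product gain. At noon g is 0.149 /mM, which gives 118 µM. Midnight gives 67.9 µM.

5. At midnight second catalyst takes up open intermediate at k(bind)·n, faster than catalyst intermediate meets reagent at k(turn)·c(reagent), and binding beats its reverse. At midnight catalyst intermediate is thus the resting state, and target leaves it by its step with reagent, a step that also runs back. We bound target by k(turn)·c(reagent)·c(second catalyst)·t, a ceiling, since we hold all second catalyst as catalyst intermediate and drop the back step: 17.6 µM at midnight and 54.2 µM at noon. Noon's ceiling is far less than c(reagent) and far less than n, so we hold c(reagent) at its charge and do not take target off n.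

6. Winter has a = 0.0253 /s and B = 0.0499 /s, so n = 0.946 mM, counted side product 104 µM and target 31.6 µM.

7. Dawn runs in two stages. The cold stage leaves 1.40 mM of substrate and n = 0.291 mM. The hot stage restarts the formula from there and adds 0.695 mM. Each stage's gain acts on its own rise in n squared, so we reckon dawn at 140 µM of counted side product and a target ceiling of 46.9 µM.

8. Our shares are 31.5% for noon, 20.5% for midnight, 25.1% for dawn and 23.2% for winter, and the leader is noon.

The forecast names noon with 26.5%, 18%, 20.5% and 20.5% for noon, midnight, dawn and winter, on the ground that “heat raises target almost threefold”, and each of its shares stands lower than ours .

The simulation gives noon as leader, with 27.3% for noon, 18.5% for midnight, 22.3% for dawn and 21.1% for winter.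

At noon the opening step used substrate at 0.34 of the self-condensation rate at the start and 19 times it at 1.00 min, and noon's open intermediate, target and catalyst intermediate, with each side product counted at the one open intermediate it took, together read 43.2% of the substrate charged, on which the gain gives 5.55% against a side product reading of 5.21%. In the neighbour flask, noon with 3.4 mM of substrate, the same gain and ceiling give a share of 21.0%, and that flask reads 19.1%.

(The constants used here belong to no real substance; the flask was simulated.)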